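**Retrosynthetic overview**
- Guidongnin ⇐ exo-face hydride reduction of the 16-en-15-one ⇐ α-methylenation of a 15-ketone that already holds every ring.
- Key step: rings C and D and the C8 quaternary centre are made in one operation. The C11 aldehyde, as its samarium ketyl (polarity-reversed carbonyl carbon), bonds to the electrophilic C9 of a C8=C9 unsaturated δ-lactone, and the enolate so formed closes C8–C15 onto a pendant methyl ester.
- That precursor ⇐ spiro bis-lactone + methyl (R)-3-(iodomethyl)pent-4-enoate (from butenolide by asymmetric vinyl addition), through C8 alkylation, dehydrogenation and anti-Markovnikov oxidation of the vinyl group.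
- Spiro δ-lactone and C10 ⇐ titanium-mediated radical coupling of a C10–C20 spiro-epoxide with an acrylate; γ-lactone ⇐ carbonylative lactonisation of a vinyl triflate; C4 ⇐ asymmetric hydroxymethylation of 2-methylcyclohexanone.
- Ring order: A (bought) → γ-lactone → spiro δ-lactone → C and D together in the key step.

Assumption: atoms carry ent-kaurane numbers; for the two catalytic asymmetric steps the ligand antipode named is the one expected by analogy, and it would be exchanged if the first run showed the opposite sense.

**Route**

Step 1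
Reactants: 1 2-methylcyclohexan-1-one
Product: 2 2-methyl-1-(trimethylsilyloxy)cyclohex-1-ene
Conditions: Me3SiCl, Et3N, DMF, 130 °C; distil
Reagents that add atoms: chlorotrimethylsilane, C[Si](C)(C)Cl
Why: Thermodynamic silyl enol ether formation (House conditions) favours the tetrasubstituted enol ether, which fixes the carbon that becomes the C4 quaternary centre; no stereocentre is formed.

Step 2
Reactants: 2 2-methyl-1-(trimethylsilyloxy)cyclohex-1-ene
Product: 3 (S)-2-(hydroxymethyl)-2-methylcyclohexan-1-one
Conditions: aq. HCHO, Sc(O3SCF3)3 (10 mol%), (R,R)-6,6'-bis(1-hydroxy-2,2-dimethylpropyl)-2,2'-bipyridine (12 mol%), DME/H2O, −20 °C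
Reagents that add atoms: formaldehyde, C=O
Why: Catalytic asymmetric Mukaiyama aldol with aqueous formaldehyde (Kobayashi hydroxymethylation), in which the chiral scandium–bipyridine complex lets the prochiral enolate attack through one face and so sets the C4 quaternary centre (C19 installed).

Step 3
Reactants: 3 (S)-2-(hydroxymethyl)-2-methylcyclohexan-1-one
Product: 5 (S)-6-(hydroxymethyl)-2,6-dimethylcyclohex-1-en-1-yl trifluoromethanesulfonate, via dimethyl hydroxy ketone 4 (not isolated)
Conditions: LiN(iPr)2 (2.2 equiv), THF, −78 → 0 °C; MeI (1.05 equiv), −78 → −20 °C; LiN(iPr)2 (1.2 equiv), −78 → 0 °C; PhNTf2; H2O work-up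
Reagents that add atoms: iodomethane, CI; N-phenylbis(trifluoromethanesulfonimide), O=S(=O)(N(c1ccccc1)S(=O)(=O)C(F)(F)F)C(F)(F)F
Why: Enolate C-methylation of the alkoxide/enolate dianion at the only enolisable carbon (C10, adds C20) followed by enolate O-triflation in the same pot, as known for 2,2,6-trimethylcyclohexanone; the transient C10 centre is erased and the neopentyl alkoxide is too hindered to be triflated.

Step 4
Reactants: 5 (S)-6-(hydroxymethyl)-2,6-dimethylcyclohex-1-en-1-yl trifluoromethanesulfonate
Product: 6 (3aR)-3a,7-dimethyl-3a,4,5,6-tetrahydro-2-benzofuran-1(3H)-one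
Conditions: CO (1 atm), Pd(PPh3)4 (5 mol%), Et3N, MeCN, 65 °C
Reagents that add atoms: carbon monoxide, [C-]#[O+]
Why: Palladium-catalysed carbonylative lactonisation, in which zerovalent palladium inserts into the vinyl triflate, CO inserts, and the homoallylic hydroxyl captures the acyl palladium to close the five-membered α-alkylidene lactone (C6 placed on C5); C4 is untouched.

Step 5
Reactants: 6 (3aR)-3a,7-dimethyl-3a,4,5,6-tetrahydro-2-benzofuran-1(3H)-one
Product: 7 (3aR,7aS)-3a-methyl-7-methylidenehexahydro-2-benzofuran-1(3H)-one
Conditions: LiN(iPr)2, THF, −78 °C; AcOH, −78 °C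
Reagents that add atoms: none
Why: Deconjugative protonation, in which the carbonyl-bound amide removes a proton from the γ-methyl (C20) lying syn to the lactone carbonyl and kinetic α-protonation of the exocyclic dienolate on the convex face gives the cis-fused exo-methylene lactone (sets C5).

Step 6
Reactants: 7 (3aR,7aS)-3a-methyl-7-methylidenehexahydro-2-benzofuran-1(3H)-one
Product: 8 spiro-epoxide of 7 across C10–C20
Conditions: mCPBA, NaHCO3, CH2Cl2, 0 °C
Reagents that add atoms: 3-chloroperoxybenzoic acid, O=C(OO)c1cccc(Cl)c1
Why: Prilezhaev epoxidation of the only alkene; either epoxide epimer serves because C10 becomes a planar radical in the next step.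

Step 7
Reactants: 8 spiro-epoxide of 7 across C10–C20; 9 2,2,2-trifluoroethyl prop-2-enoate
Product: 11 spiro bis-lactone (6,19-γ-lactone and 7,20-δ-lactone), via hydroxy ester 10 (not isolated)
Conditions: (C5H5)2TiCl2 (2.2 equiv), Zn dust, THF, 23 °C; then 8 and 9 (5 equiv); 1 M HCl work-up
Reagents that add atoms: none
Why: Nugent–RajanBabu epoxide opening by trivalent titanium gives the tertiary C10 radical, whose Giese addition to the acrylate occurs anti to the axial C19 methylene and C6 of the cis-fused lactone (sets C10 with C20 on the γ-lactone face, by analogy with γ-cyclogeranyl epoxides), after which the C20 alkoxide expels trifluoroethoxide to close the δ-lactone.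

Step 8
Reactants: 12 furan-2(5H)-one; 13 potassium vinyltrifluoroborate
Product: 14 (R)-4-ethenyloxolan-2-one
Conditions: [Rh(C8H12)2]PF6 (3 mol%; C8H12 = 1,5-cyclooctadiene), (R)-BINAP (3.3 mol%), toluene/H2O, 100 °C
Reagents that add atoms: none
Why: Hayashi–Miyaura rhodium-catalysed asymmetric 1,4-addition, in which the vinyl–rhodium–BINAP species inserts the butenolide on one enantioface and sets the future C13 centre.

Step 9
Reactants: 14 (R)-4-ethenyloxolan-2-one
Product: 16 methyl (R)-3-(iodomethyl)pent-4-enoate, via silyl ester 15 (not isolated)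
Conditions: Me3SiI, CH2Cl2, 23 °C; then MeOH, 0 → 23 °C
Reagents that add atoms: iodotrimethylsilane, C[Si](C)(C)I; methanol, CO
Why: Olah lactone cleavage, in which silyl activation and SN2 attack of iodide at the CH2–O carbon give the silyl 4-iodo ester that acidic methanol converts into the methyl ester; the stereocentre is not involved.

Step 10
Reactants: 11 spiro bis-lactone; 16 methyl (R)-3-(iodomethyl)pent-4-enoate
Product: 17 C8-alkylated spiro bis-lactone (both C8 epimers)
Conditions: LiN(iPr)2 (1.1 equiv), THF, −78 °C; then 16, (Me2N)3PO, −78 → −20 °C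
Reagents that add atoms: none
Why: Lactone enolate alkylation, in which the amide removes the open C8 proton of the δ-lactone (the γ-lactone α-proton is flanked by two quaternary carbons) and SN2 at the primary iodide forms C8–C14; the lactone enolate is too weak a base to enolise the ester of 16, and the C8 centre is removed in the next step.

Step 11
Reactants: 17 C8-alkylated spiro bis-lactone
Product: 20 C8=C9 unsaturated spiro bis-lactone carrying the vinyl ester side chain, via selenide 18 (not isolated), via selenoxide 19 (not isolated)
Conditions: LiN(SiMe3)2, THF, −78 → −40 °C; PhSeBr, −78 °C; then 30% H2O2, pyridine, CH2Cl2, 0 → 23 °C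
Reagents that add atoms: none
Why: Reich selenoxide dehydrogenation, in which the more acidic lactone α-position is selenenylated and the selenoxide undergoes syn-elimination into the ring (C8=C9), as 2-alkyl-2-selenocyclohexanones do, leaving the vinyl group and the esters alone.

Step 12
Reactants: 20 C8=C9 unsaturated spiro bis-lactone carrying the vinyl ester side chain
Product: 21 aldehyde (side chain C8–CH2–CH(CH2CHO)–CH2CO2Me)
Conditions: PdCl2(PhCN)2 (10 mol%), CuCl2·2H2O (10 mol%), AgNO2 (5 mol%), O2 (1 atm), tBuOH/MeNO2 15:1, 23 °C
Reagents that add atoms: dioxygen, O=O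
Why: Nitrite-modified aldehyde-selective (anti-Markovnikov) Wacker oxidation acts only on the terminal vinyl group, since the conjugated trisubstituted lactone alkene is inert; no stereocentre is touched.

Step 13
Reactants: 21 aldehyde
Product: 23 11-hydroxy-15-oxo-17-nor-6,7-seco-ent-kaurane-6,19:7,20-diolide, via samarium enolate 22 (not isolated)
Conditions: SmI2 (2.3 equiv, 0.1 M in THF) added to 21 in THF, −78 → 23 °C, no proton source, no HMPA; cold aq. NH4Cl quench
Reagents that add atoms: none
Why: Proposed new method: divalent samarium reduces the C11 aldehyde to a ketyl radical anion (a polarity-reversed, acyl-anion-type carbon) that adds 6-endo to C9 of the unsaturated δ-lactone through a chair-like transition state on the alkene face anti to C5, with the samarium-bound oxygen chelated to the lactone carbonyl (sets C9 and the C11 hydroxyl trans to H-9); a second electron gives the trivalent samarium lactone enolate, whose C8 attacks the CH2CO2Me arm on C13 in a 5-exo-trig Dieckmann acylation on the face of that arm (sets the C8 quaternary centre), and the chelated tetrahedral intermediate collapses to the C15 ketone only on quench, so no alkoxide is free for a retro-Claisen; the closest known reactions are SmI2 aldehyde–unsaturated-lactone cyclisations whose samarium enolate is trapped by an intramolecular aldol, and Dieckmann condensations of metal enolates.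

Step 14
Reactants: 23 11-hydroxy-15-oxo-17-nor-6,7-seco-ent-kaurane-6,19:7,20-diolide
Product: 25 11-hydroxy-15-oxo-6,7-seco-ent-kaur-16-ene-6,19:7,20-diolide, via Mannich base 24 (not isolated)
Conditions: (CH2O)n, PhNHMe·CF3CO2H, THF, 65 °C
Reagents that add atoms: formaldehyde (from paraformaldehyde), C=O
Why: Gras α-methylenation (Mannich condensation, then loss of N-methylaniline) at C16, the only enolisable position of the C15 ketone, under mildly acidic conditions that leave both lactones and the free alcohol alone.

Step 15
Reactants: 25 11-hydroxy-15-oxo-6,7-seco-ent-kaur-16-ene-6,19:7,20-diolide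
Product: 26 Guidongnin
Conditions: NaBH4, CeCl3·7H2O, MeOH, −78 → −40 °C
Reagents that add atoms: none
Why: Luche reduction delivers hydride 1,2 to the enone from the open exo face of the bicyclo[3.2.1]octanone (the endo face is screened by the axial C11–H of ring C), giving the endo C15 alcohol of the target, and does not reduce the lactones.

**Compound list**
1 | 2-methylcyclohexan-1-one (racemic) | CC1CCCCC1=O | starting material
2 | 2-methyl-1-(trimethylsilyloxy)cyclohex-1-ene | CC1=C(O[Si](C)(C)C)CCCC1 | intermediate
3 | (S)-2-(hydroxymethyl)-2-methylcyclohexan-1-one | O=C1CCCC[C@@]1(C)CO | intermediate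
4 | (2S)-2-(hydroxymethyl)-2,6-dimethylcyclohexan-1-one (both C6 epimers; lithium alkoxide in the flask) | CC1CCC[C@@](C)(CO)C1=O | intermediate
5 | (S)-6-(hydroxymethyl)-2,6-dimethylcyclohex-1-en-1-yl trifluoromethanesulfonate | CC1=C(OS(=O)(=O)C(F)(F)F)[C@](C)(CO)CCC1 | intermediate
6 | (3aR)-3a,7-dimethyl-3a,4,5,6-tetrahydro-2-benzofuran-1(3H)-one (C5=C10 conjugated lactone) | CC1=C2C(=O)OC[C@]2(C)CCC1 | intermediate
7 | (3aR,7aS)-3a-methyl-7-methylidenehexahydro-2-benzofuran-1(3H)-one (cis-fused) | C=C1CCC[C@@]2(C)COC(=O)[C@H]21 | intermediate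
8 | spiro-epoxide of 7 (oxirane across C10–C20; both C10 epimers; cis ring fusion kept) | C1OC12CCC[C@@]3(C)COC(=O)[C@H]32 | intermediate
9 | 2,2,2-trifluoroethyl prop-2-enoate | C=CC(=O)OCC(F)(F)F | starting material
10 | δ-hydroxy ester: cis-fused γ-lactone whose C10 carries CH2OH (C20, γ-lactone face) and CH2CH2CO2CH2CF3 (H-5 face) | OC[C@@]1(CCC(=O)OCC(F)(F)F)CCC[C@@]2(C)COC(=O)[C@H]21 | intermediate
11 | spiro bis-lactone: cis-fused 6,19-γ-lactone on ring A and 7,20-δ-lactone spiro at C10 (C20 on the γ-lactone face; C9 on the H-5 face) | O=C1CC[C@@]2(CCC[C@@]3(C)COC(=O)[C@H]32)CO1 | intermediate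
12 | furan-2(5H)-one | O=C1OCC=C1 | starting material
13 | potassium vinyltrifluoroborate | C=C[B-](F)(F)F.[K+] | starting material
14 | (R)-4-ethenyloxolan-2-one | C=C[C@H]1CC(=O)OC1 | intermediate
15 | trimethylsilyl (R)-3-(iodomethyl)pent-4-enoate | C=C[C@@H](CC(=O)O[Si](C)(C)C)CI | intermediate
16 | methyl (R)-3-(iodomethyl)pent-4-enoate | C=C[C@@H](CC(=O)OC)CI | intermediate
17 | 11 alkylated at C8 with CH2–CH(CH=CH2)–CH2CO2Me (side-chain centre as in 16; both C8 epimers) | C=C[C@@H](CC(=O)OC)CC1C[C@@]2(CCC[C@@]3(C)COC(=O)[C@H]32)COC1=O | intermediate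
18 | C8 phenylselenide of 17 | C=C[C@@H](CC(=O)OC)CC1([Se]c2ccccc2)C[C@@]2(CCC[C@@]3(C)COC(=O)[C@H]32)COC1=O | intermediate
19 | C8 selenoxide of 17 | C=C[C@@H](CC(=O)OC)CC1([Se](=O)c2ccccc2)C[C@@]2(CCC[C@@]3(C)COC(=O)[C@H]32)COC1=O | intermediate
20 | C8=C9 unsaturated spiro bis-lactone with C8–CH2–CH(CH=CH2)–CH2CO2Me | C=C[C@@H](CC(=O)OC)CC1=C[C@@]2(CCC[C@@]3(C)COC(=O)[C@H]32)COC1=O | intermediate
21 | aldehyde: C8–CH2–CH(CH2CHO)–CH2CO2Me on the unsaturated spiro bis-lactone (C14; C13; C12–C11; C16–C15) | O=CC[C@@H](CC(=O)OC)CC1=C[C@@]2(CCC[C@@]3(C)COC(=O)[C@H]32)COC1=O | intermediate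
22 | tricyclic trivalent samarium lactone enolate and C11 alkoxide (ring C closed, C9–C11 formed) | COC(=O)C[C@@H]1C[C@@H](O[Sm](I)I)[C@@H]2C(=C(O[Sm](I)I)OC[C@]23CCC[C@@]4(C)COC(=O)[C@H]43)C1 | intermediate
23 | 11-hydroxy-15-oxo-17-nor-6,7-seco-ent-kaurane-6,19:7,20-diolide (11-OH trans to H-9) | C1[C@@H]2C[C@@H](O)[C@H]3[C@@]4(CCC[C@@]5(C)COC(=O)[C@H]54)COC(=O)[C@]3(C2)C1=O | intermediate
24 | C16 (N-methylanilino)methyl Mannich base of 23 (C16 epimers) | CN(CC1[C@@H]2C[C@@H](O)[C@H]3[C@@]4(CCC[C@@]5(C)COC(=O)[C@H]54)COC(=O)[C@]3(C2)C1=O)c1ccccc1 | intermediate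
25 | 11-hydroxy-15-oxo-6,7-seco-ent-kaur-16-ene-6,19:7,20-diolide | C=C1[C@@H]2C[C@@H](O)[C@H]3[C@@]4(CCC[C@@]5(C)COC(=O)[C@H]54)COC(=O)[C@]3(C2)C1=O | intermediate
26 | Guidongnin | C=C1[C@@H]2C[C@@H](O)[C@H]3[C@@]4(CCC[C@@]5(C)COC(=O)[C@H]54)COC(=O)[C@]3(C2)[C@@H]1O | target

**Step count and risk**

Total: 15 steps. Longest linear sequence: 13 steps (steps 1–7 and 10–15); steps 8–9 are the side branch.

Most likely to fail, first: step 13. The samarium enolate may be protonated or stay unreactive toward the ester before the Dieckmann closure, and the C11 configuration rests on the chelation argument. The fallback sets out from 21 and separates the two bond formations. SmI2 with tBuOH in THF at −78 °C gives only the ketyl–olefin cyclisation and protonates the enolate, which leads to the tricyclic hydroxy lactone ester F1. Ring D is then closed in a separate polar step: LiN(SiMe3)2 (2.2 equiv) forms the C11 alkoxide and C8 enolate of F1 in THF at −78 → 0 °C, and an inverse acidic quench after the Dieckmann condensation gives 23, where the route is rejoined.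

Second: step 11. The base may enolise the methyl ester instead of the lactone, and the selenoxide may eliminate toward C14. The fallback sets out from 11 and uses 16, replaces steps 10 and 11, and comes back at 20. The ring alkene is made before the side chain is attached: palladium-catalysed α,β-dehydrogenation of the zinc enolate of 11 (LiN(iPr)2, ZnCl2, then [Pd(C3H5)Cl]2 and allyl acetate, 60 °C) gives the unsaturated spiro bis-lactone F2. Iodination with I2 and pyridine in CH2Cl2 gives the α-iodo unsaturated lactone F3. Zinc dust and LiCl in THF convert 16 into the alkylzinc iodide F4, and Negishi coupling of F3 and F4 with PdCl2[1,1'-bis(diphenylphosphino)ferrocene] gives 20 without the ester ever meeting a strong base.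

Third: step 5. Deprotonation at the ring CH2 (C1) instead of the methyl group, or protonation to the trans-fused lactone, would give the wrong isomer. The fallback sets out from 6 and comes back at 7 by photochemical deconjugation (254 nm, pentane, catalytic 1,2-dimethylimidazole). Photoenolisation is a 1,5-hydrogen shift that can only take a hydrogen from the C20 methyl lying syn to the carbonyl, and ketonisation of the photodienol at C5 gives 7. This fallback makes no compound outside the list (F0).

**Further compounds**
F1 | step 13 | tricyclic hydroxy lactone ester (ring C closed; C11-OH; C8–H; CH2CO2Me on C13) | COC(=O)C[C@@H]1C[C@@H](O)[C@@H]2C(C1)C(=O)OC[C@]23CCC[C@@]4(C)COC(=O)[C@H]43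
F2 | step 11 | unsaturated spiro bis-lactone (C8=C9, no side chain) | O=C1C=C[C@@]2(CCC[C@@]3(C)COC(=O)[C@H]32)CO1
F3 | step 11 | α-iodo unsaturated spiro bis-lactone (iodine on C8) | O=C1C(I)=C[C@@]2(CCC[C@@]3(C)COC(=O)[C@H]32)CO1
F4 | step 11 | alkylzinc iodide from 16 | C=C[C@@H](CC(=O)OC)C[Zn]I
F0 | step 5 | none | none
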